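**Retrosynthetic overview**
- The target is cut between the ester OCH2 carbon and the neighbouring CH stereocentre. This gives the chloromethyl ester of the O-protected (Z)-acid (an acyloxymethyl cation source that already carries the whole acid part) and (E)-1-(4-methoxyphenyl)penta-1,4-diene.
- Enabling feature: the 4-methoxyphenyl ring on the carbinol carbon next to that CH stabilises a cation there, and the carbinol O and ester O stand 1,3 to each other. The six atoms O–CH(Ar)–CH–CH2–O–C(acyl) therefore map onto a 1,3-dioxan-2-ylium ring.
- Rings: both benzene rings are bought. The only ring closed is this temporary dioxanylium ring in the key step, and it is opened in the same flask to the hydroxy ester with both stereocentres in place.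
- The 3,4-dimethoxystyryl end is added afterwards by cross-metathesis, because a second electron-rich styrene would compete for the cation. Removal of the chloroacetate ends the route.
- The (Z)-acid comes from crotonaldehyde through (Z)-2-iodobut-2-en-1-ol and carbonylation with retention.

Key step: step 7

Assumption: the sense of asymmetric induction of the chiral anion in step 7 cannot be predicted with certainty; the route is written for the catalyst antipode that gives the drawn configuration, to be identified in a first experiment.

**Route**

Step 1
Reactants: 1 (E)-but-2-enal (crotonaldehyde)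
Product: 2 (Z)-2-iodobut-2-enal
Conditions: I2 (1.5 equiv), K2CO3 (1.2 equiv), DMAP (0.2 equiv), THF–H2O, rt
Reagents that add atoms: iodine II
Why: α-Iodination of the enal by the Baylis–Hillman-type sequence (conjugate addition of DMAP, iodination of the enolate, E1cB loss of DMAP) should give the thermodynamic (Z)-iodoenal, in which CH3 stays trans to CHO.

Step 2
Reactants: 2 (Z)-2-iodobut-2-enal
Product: 3 (Z)-2-iodobut-2-en-1-ol
Conditions: NaBH4 (0.5 equiv), CeCl3·7H2O (1 equiv), MeOH, 0 °C
Reagents that add atoms: none
Why: Luche 1,2-reduction of the aldehyde should leave the alkenyl iodide and the double-bond geometry untouched.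

Step 3
Reactants: 3 (Z)-2-iodobut-2-en-1-ol
Product: 4 (Z)-2-(hydroxymethyl)but-2-enoic acid
Conditions: Pd(OAc)2 (5 mol %), PPh3 (10 mol %), CO (1 atm), K2CO3 (3 equiv), DMF–H2O, 50 °C; then 1 M HCl to pH 2
Reagents that add atoms: carbon monoxide [C-]#[O+]; water O
Why: Palladium-catalysed hydroxycarbonylation of the alkenyl iodide (oxidative addition, CO insertion, hydrolysis of the acyl-palladium) proceeds with retention of alkene geometry, so CO2H should take the place of iodine cis to CH3 and give the (Z)-acid.

Step 4
Reactants: 4 (Z)-2-(hydroxymethyl)but-2-enoic acid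
Product: 5 (Z)-2-[(2-chloroacetoxy)methyl]but-2-enoic acid
Conditions: (ClCH2CO)2O (1.3 equiv), pyridine (2.5 equiv), CH2Cl2, 0 °C; then H2O–THF, dilute HCl wash
Reagents that add atoms: chloroacetic anhydride O=C(CCl)OC(=O)CCl
Why: O-Acylation of the primary allylic hydroxyl (any mixed anhydride at the carboxyl group is hydrolysed in the aqueous work-up) should give the chloroacetate, an electron-poor protecting group whose oxygen cannot capture the cation of step 7 and which is removable beside other esters.

Step 5
Reactants: 5 (Z)-2-[(2-chloroacetoxy)methyl]but-2-enoic acid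
Product: 6 chloromethyl (Z)-2-[(2-chloroacetoxy)methyl]but-2-enoate
Conditions: ClCH2OSO2Cl (1.2 equiv), NaHCO3 (4 equiv), Bu4NHSO4 (10 mol %), CH2Cl2–H2O, 0 °C to rt
Reagents that add atoms: chloromethyl chlorosulfate ClCOS(=O)(=O)Cl
Why: Phase-transfer O-alkylation of the carboxylate by chloromethyl chlorosulfate (chlorosulfate leaves, the C–Cl bond stays) is the standard route to chloromethyl esters and should not touch the alkene geometry.

Step 6
Reactants: 7 (E)-2-(4-methoxyphenyl)vinylboronic acid
Product: 8 1-methoxy-4-[(1E)-penta-1,4-dien-1-yl]benzene
Conditions: allyl bromide (1.5 equiv), Pd(PPh3)4 (3 mol %), K2CO3 (2 equiv), THF–H2O, 60 °C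
Reagents that add atoms: allyl bromide C=CCBr
Why: Suzuki–Miyaura allyl–alkenyl coupling through a π-allylpalladium intermediate should keep the (E)-geometry of the alkenylboronic acid and give the skipped diene.

Step 7
Reactants: 8 1-methoxy-4-[(1E)-penta-1,4-dien-1-yl]benzene, 6 chloromethyl (Z)-2-[(2-chloroacetoxy)methyl]but-2-enoate
Product: 12 (2S)-2-[(S)-hydroxy(4-methoxyphenyl)methyl]pent-4-en-1-yl (Z)-2-[(2-chloroacetoxy)methyl]but-2-enoate, via acyloxymethyl cation 9 (not isolated), via 1,3-dioxan-2-ylium ion 10 (not isolated), via cyclic hemiorthoester 11 (not isolated)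
Conditions: Ag2CO3 (1.2 equiv), IDPi confined imidodiphosphorimidate acid (5 mol %; the antipode that gives (4S,5S)-10), 4 Å MS, PhMe–CH2Cl2, −40 °C, slow addition of 6 (1.2 equiv); then aq NaCl–NaHCO3, 0 °C
Reagents that add atoms: silver(I) carbonate [Ag+].[Ag+].[O-]C([O-])=O; water O
Why: Proposed new method: the silver salt of the chiral IDPi anion (formed and re-formed from insoluble Ag2CO3, i.e. chiral-anion phase transfer) should take chloride from 6, and the ion-paired acyloxymethyl cation 9 should be attacked by the 4-methoxystyryl C=C of 8 at its β-carbon, so that the new C–C bond joins the OCH2 carbon to the future CH stereocentre and the charge arrives on the 4-methoxybenzylic carbon. The closest known reaction types are the confined-acid-catalysed asymmetric intermolecular Prins reaction of aryl olefins with formaldehyde, the Lewis-acid addition of chloromethyl esters and ethers across olefins, and silver-carbonate chiral-anion phase-transfer halide abstraction. The ester carbonyl oxygen then closes the temporary six-membered 1,3-dioxan-2-ylium ring 10 by O–C bond formation at the benzylic cation (a six-membered closure with the cationic carbon inside the ring; overall a stepwise polar [4+2] addition of the O=C–O–CH2(+) unit across the olefin). The CH stereocentre is set in the C–C bond formation by the confined chiral anion, which shields one face of the olefin in the ion-pair encounter, and the carbinol centre is set in the ring closure, which should place aryl and allyl trans-diequatorial (the expected trans preference of Prins adducts of anethole-type olefins, reinforced because the anisyl cation lets the closure equilibrate). Carbonate (or water at the quench) should then add to the carboxonium carbon and not to the benzylic carbon, so that the benzylic C–O bond and its configuration are kept, and hemiorthoester 11 should collapse by loss of the more hindered, more acidic benzylic oxygen to the primary ester, which is also the thermodynamic regioisomer by 1,3-acyl shift. The step needs attack at the styryl and not at the terminal olefin or an arene, and at the β- and not the α-carbon, both secured by the 4-methoxyphenyl group (far higher π-nucleophilicity, benzylic cation), and it needs an acid side chain that cannot capture 9, secured by the chloroacetate in place of an ether or silyl ether.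

Step 8
Reactants: 12 (2S)-2-[(S)-hydroxy(4-methoxyphenyl)methyl]pent-4-en-1-yl (Z)-2-[(2-chloroacetoxy)methyl]but-2-enoate, 13 4-ethenyl-1,2-dimethoxybenzene (3,4-dimethoxystyrene)
Product: 14 (2S,4E)-5-(3,4-dimethoxyphenyl)-2-[(S)-hydroxy(4-methoxyphenyl)methyl]pent-4-en-1-yl (Z)-2-[(2-chloroacetoxy)methyl]but-2-enoate
Conditions: Hoveyda–Grubbs II (5 mol %), 13 (3 equiv), CH2Cl2, 40 °C
Reagents that add atoms: none
Why: Olefin cross-metathesis of the terminal alkene with excess styrene should be (E)-selective under thermodynamic control, while the trisubstituted electron-poor butenoate C=C, the free alcohol and both stereocentres are inert to the ruthenium carbene.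

Step 9
Reactants: 14 (2S,4E)-5-(3,4-dimethoxyphenyl)-2-[(S)-hydroxy(4-methoxyphenyl)methyl]pent-4-en-1-yl (Z)-2-[(2-chloroacetoxy)methyl]but-2-enoate
Product: 15 (2S,4E)-5-(3,4-dimethoxyphenyl)-2-[(S)-hydroxy(4-methoxyphenyl)methyl]pent-4-en-1-yl (Z)-2-(hydroxymethyl)but-2-enoate (CNP0210582.1)
Conditions: thiourea (3 equiv), NaHCO3 (3 equiv), EtOH–THF, 50 °C
Reagents that add atoms: none
Why: S-Alkylation of thiourea at the ClCH2 group and cyclisation of the isothiouronium ester onto its own carbonyl should release the allylic alcohol under neutral conditions, so the conjugated α-branched butenoate ester, the labile 4-methoxybenzylic alcohol and both stereocentres are not touched.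

**Compound list**
1 | (E)-but-2-enal (crotonaldehyde) | C/C=C/C=O | starting material
2 | (Z)-2-iodobut-2-enal | C/C=C(I)/C=O | intermediate
3 | (Z)-2-iodobut-2-en-1-ol | C/C=C(I)/CO | intermediate
4 | (Z)-2-(hydroxymethyl)but-2-enoic acid | C/C=C(/CO)C(=O)O | intermediate
5 | (Z)-2-[(2-chloroacetoxy)methyl]but-2-enoic acid | C/C=C(/COC(=O)CCl)C(=O)O | intermediate
6 | chloromethyl (Z)-2-[(2-chloroacetoxy)methyl]but-2-enoate | C/C=C(/COC(=O)CCl)C(=O)OCCl | intermediate
7 | (E)-2-(4-methoxyphenyl)vinylboronic acid | COc1ccc(/C=C/B(O)O)cc1 | starting material
8 | 1-methoxy-4-[(1E)-penta-1,4-dien-1-yl]benzene | C=CC/C=C/c1ccc(OC)cc1 | intermediate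
9 | [(Z)-2-[(2-chloroacetoxy)methyl]but-2-enoyl]oxymethylium (acyloxymethyl cation, ion-paired with the chiral anion; not isolated) | C/C=C(/COC(=O)CCl)C(=O)O[CH2+] | intermediate
10 | (4S,5S)-2-[(Z)-1-[(2-chloroacetoxy)methyl]prop-1-en-1-yl]-4-(4-methoxyphenyl)-5-(prop-2-en-1-yl)-1,3-dioxan-2-ylium (not isolated) | C/C=C(/COC(=O)CCl)C1=[O+][C@H](c2ccc(OC)cc2)[C@@H](CC=C)CO1 | intermediate
11 | (4S,5S)-2-hydroxy-2-[(Z)-1-[(2-chloroacetoxy)methyl]prop-1-en-1-yl]-4-(4-methoxyphenyl)-5-(prop-2-en-1-yl)-1,3-dioxane (cyclic hemiorthoester, C-2 not defined; not isolated) | C/C=C(/COC(=O)CCl)C1(O)O[C@H](c2ccc(OC)cc2)[C@@H](CC=C)CO1 | intermediate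
12 | (2S)-2-[(S)-hydroxy(4-methoxyphenyl)methyl]pent-4-en-1-yl (Z)-2-[(2-chloroacetoxy)methyl]but-2-enoate | C/C=C(/COC(=O)CCl)C(=O)OC[C@H](CC=C)[C@H](O)c1ccc(OC)cc1 | intermediate
13 | 4-ethenyl-1,2-dimethoxybenzene (3,4-dimethoxystyrene) | C=Cc1ccc(OC)c(OC)c1 | starting material
14 | (2S,4E)-5-(3,4-dimethoxyphenyl)-2-[(S)-hydroxy(4-methoxyphenyl)methyl]pent-4-en-1-yl (Z)-2-[(2-chloroacetoxy)methyl]but-2-enoate | C/C=C(/COC(=O)CCl)C(=O)OC[C@H](C/C=C/c1ccc(OC)c(OC)c1)[C@H](O)c1ccc(OC)cc1 | intermediate
15 | (2S,4E)-5-(3,4-dimethoxyphenyl)-2-[(S)-hydroxy(4-methoxyphenyl)methyl]pent-4-en-1-yl (Z)-2-(hydroxymethyl)but-2-enoate | C/C=C(/CO)C(=O)OC[C@H](C/C=C/c1ccc(OC)c(OC)c1)[C@H](O)c1ccc(OC)cc1 | target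

**Step count**
Total steps: 9. Longest linear sequence: 8 (steps 1–5, 7–9).

**Steps most likely to fail**

Step 7 (Proposed new method). The enantiofacial discrimination by the ion-paired anion in the C–C bond formation may be poor. The acyloxymethyl cation may also be lost to fragmentation (acylium and formaldehyde) or to cationic oligomerisation of the styrene before the ring closes, and turnover of the anion at the solid carbonate may stall. Fallback with known chemistry, in which the two stereocentres are built by substrate control and the ester is attached last: it sets out from acid 5 and comes back at 12. Commercial methyl 3-(4-methoxyphenyl)-3-oxopropanoate is hydrogenated under Noyori conditions (Ru–(R)-BINAP, H2, MeOH) to methyl (3S)-3-hydroxy-3-(4-methoxyphenyl)propanoate F1. Its dianion (LDA, 2.2 equiv, THF, −78 to −20 °C) is allylated anti to the alkoxide with allyl bromide (Fráter–Seebach alkylation) to give methyl (2R,3S)-3-hydroxy-3-(4-methoxyphenyl)-2-(prop-2-en-1-yl)propanoate F2. LiAlH4 in THF reduces the ester to (1S,2S)-1-(4-methoxyphenyl)-2-(prop-2-en-1-yl)propane-1,3-diol F3, and the primary hydroxyl of this diol is esterified selectively with 5 (EDC, cat. DMAP, CH2Cl2, −20 °C) to give 12.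

Step 8. Self-metathesis of either partner and ruthenium-hydride-induced migration of the terminal double bond into the chain may outrun productive cross-metathesis, and (E)/(Z) control may be incomplete. Fallback: it sets out from 12 and comes back at 14 and makes no new compound (F0). The terminal alkene is arylated in a Mizoroki–Heck reaction with 4-iodo-1,2-dimethoxybenzene (Pd(OAc)2, Bu4NCl, NaHCO3, DMF, 50 °C), in which β-hydride elimination toward conjugation should give the (E)-styrene directly.

Step 3. The acyl-palladium intermediate may be captured by the neighbouring hydroxyl (lactone or oligoester formation), the allylic C–O bond may ionise on palladium, and the water-soluble hydroxy acid may be lost on isolation. Fallback: it sets out from 3 and comes back at 4 and makes no new compound (F0). Alcohol 3 is deprotonated with n-BuLi (1 equiv) and subjected to iodine–lithium exchange with t-BuLi (2 equiv) in Et2O at −78 °C; the configurationally stable alkenyllithium alkoxide is carboxylated with CO2 and acidified to give 4.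

**Further compounds**
F1 | step 7 | methyl (3S)-3-hydroxy-3-(4-methoxyphenyl)propanoate | COC(=O)C[C@H](O)c1ccc(OC)cc1
F2 | step 7 | methyl (2R,3S)-3-hydroxy-3-(4-methoxyphenyl)-2-(prop-2-en-1-yl)propanoate | COC(=O)[C@H](CC=C)[C@H](O)c1ccc(OC)cc1
F3 | step 7 | (1S,2S)-1-(4-methoxyphenyl)-2-(prop-2-en-1-yl)propane-1,3-diol | OC[C@H](CC=C)[C@H](O)c1ccc(OC)cc1
F0 | step 8 | none | none
F0 | step 3 | none | none
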